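**Plan**

- Retrosynthesis: remove the exocyclic methylene, open O1–C2 of the oxane (retro-oxa-Michael) and cut C2–Cα (Wittig), then cut the side chain between C2′ (allylic CH2) and C3′ (CH of the first alkene), i.e. C1–C2 of the farnesyl unit. The alkenyl partner goes back to a terminal enyne made from geranyl bromide, the ring partner to 4-(hydroxymethyl)cyclohexanone.
- Forward: the C14 (E)-alkenyl iodide is made by propargylation, desilylation and carboalumination/iodination. The C7 iodo-lactone is made by enantioselective Baeyer–Villiger ring expansion, 7→6 translactonisation and iodination. The two are joined by Negishi coupling, then the lactone is reduced, homologated, reclosed to the oxane, α-methylenated and saponified.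
- Feature that makes the key event possible: C3′ is the CH of an (E)-trisubstituted alkene whose methyl is cis to C2′, which is the outcome of syn methyl–metal addition to a terminal alkyne. C2′ is a primary CH2 two carbons from C5 with no β-heteroatom, and the oxane ring can be carried as its C2 lactone (O1 acylated), so C2′ can bear zinc.
- Stereochemistry: C5 comes from catalyst-controlled desymmetrisation of the mirror-symmetric cyclohexanone, a temporary carbocycle cleaved by oxygen insertion. C2 comes from thermodynamic control in the reversible oxa-Michael closure (2,5-trans, both groups equatorial). The C3′ alkene comes from the carboalumination and the C7′ alkene from geranyl bromide.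

Key step: step 6

Remark: in step 4 the sense of induction follows the ligand enantiomer; the enantiomer that gives the (5R) lactone is meant.

**Route**

Step 1
Reactants: 1 geranyl bromide; 2 trimethyl(prop-1-yn-1-yl)silane
Product: 4 [(5E)-6,10-dimethylundeca-5,9-dien-1-yn-1-yl]trimethylsilane, via propargyllithium 3 (not isolated)
Conditions: n-BuLi, THF, −78 → −20 °C; then 1, −78 °C → rt
Reagents that add atoms: none
Why: Alkylation of a lithiated silylpropyne (propargylation): the silyl-capped propargyl anion should attack the unhindered primary allylic bromide by SN2 at its CH2 terminus, the bulky silyl group disfavouring the allenyl mode, and the 2E alkene of the geranyl unit is not touched.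

Step 2
Reactants: 4 [(5E)-6,10-dimethylundeca-5,9-dien-1-yn-1-yl]trimethylsilane
Product: 5 (5E)-6,10-dimethylundeca-5,9-dien-1-yne
Conditions: K2CO3 (0.2 equiv), MeOH, rt
Reagents that add atoms: none
Why: Base-catalysed protodesilylation of an alkynylsilane by methoxide, to which the isolated trisubstituted alkenes are inert.

Step 3
Reactants: 5 (5E)-6,10-dimethylundeca-5,9-dien-1-yne
Product: 7 (1E,5E)-1-iodo-2,6,10-trimethylundeca-1,5,9-triene, via alkenylalane 6 (not isolated)
Conditions: Me3Al (2 equiv), Cp2ZrCl2 (0.25 equiv), CH2Cl2, 0 °C → rt; then I2, THF, −30 → 0 °C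
Reagents that add atoms: trimethylaluminium C[Al](C)C; iodine II
Why: Zirconium-catalysed carboalumination (Negishi carboalumination) should add methyl and aluminium syn across the terminal alkyne with methyl on the internal carbon, and iodinolysis of the C–Al bond goes with retention, so iodine ends cis to the new methyl (E) while the trisubstituted alkenes do not react.

Step 4
Reactants: 8 4-(hydroxymethyl)cyclohexan-1-one
Product: 10 (5R)-5-(2-hydroxyethyl)oxan-2-one, via seven-membered lactone 9 (not isolated)
Conditions: m-CPBA, Sc(OTf)3 (5 mol %), chiral N,N′-dioxide ligand (5 mol %), EtOAc, −20 °C; then CSA (5 mol %), CH2Cl2, rt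
Reagents that add atoms: 3-chloroperbenzoic acid OOC(=O)c1cccc(Cl)c1
Why: Catalytic enantioselective Baeyer–Villiger desymmetrisation: the chiral scandium complex should differentiate the two enantiotopic migrating CH2 groups of the prochiral ketone and so set the stereocentre that becomes C5, after which acid moves the acyl group to the free CH2OH (translactonisation to the more stable six-membered lactone) and frees the 2-hydroxyethyl arm without touching that centre.

Step 5
Reactants: 10 (5R)-5-(2-hydroxyethyl)oxan-2-one
Product: 11 (5R)-5-(2-iodoethyl)oxan-2-one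
Conditions: I2, PPh3, imidazole, CH2Cl2, 0 °C → rt
Reagents that add atoms: iodine II
Why: Appel-type iodination by SN2 displacement of the alkoxyphosphonium at the primary carbon, which leaves the lactone and the remote stereocentre unchanged.

Step 6
Reactants: 11 (5R)-5-(2-iodoethyl)oxan-2-one; 7 (1E,5E)-1-iodo-2,6,10-trimethylundeca-1,5,9-triene
Product: 13 (5S)-5-[(3E,7E)-4,8,12-trimethyltrideca-3,7,11-trien-1-yl]oxan-2-one, via alkylzinc iodide 12 (not isolated)
Conditions: Zn dust (activated by BrCH2CH2Br and Me3SiCl), THF, 35 °C; then 7, Pd(PPh3)4 (5 mol %), THF, rt → 45 °C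
Reagents that add atoms: none
Why: Zinc metal inserts into the primary C–I bond of 11 to give alkylzinc iodide 12, which is too weakly nucleophilic to attack its own lactone; zerovalent palladium then adds oxidatively into the alkenyl C–I bond of 7, the alkyl group passes from zinc to palladium, and reductive elimination forms the CH2–CH= bond. The closest known reaction type is the Negishi alkyl–alkenyl cross-coupling of functionalised primary alkylzinc halides with (E)-2-methyl-1-iodoalk-1-enes, the standard way to join 1,5-diene isoprenoid units. No ring is closed and no stereocentre is formed; C5 lies two carbons from the metal-bearing carbon and is not touched (its descriptor changes from R to S only because the priorities of the two arms change), and the E geometry from step 3 should be carried through because oxidative addition and reductive elimination are both stereoretentive. The step needs chemoselectivity for the C–I bond of 7 over the lactone carbonyl and the alkenes, and reductive elimination faster than β-hydride elimination; the first is secured by the low nucleophilicity of the organozinc and by the lactone oxidation level, which keeps O1 acylated so that no free hydroxyl can quench the reagent or displace the iodide, and the second by the primary unbranched CH2CH2 arm with no heteroatom β to zinc.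

Step 7
Reactants: 13 (5S)-5-[(3E,7E)-4,8,12-trimethyltrideca-3,7,11-trien-1-yl]oxan-2-one
Product: 14 (5S)-5-[(3E,7E)-4,8,12-trimethyltrideca-3,7,11-trien-1-yl]oxan-2-ol (mixture of C2 epimers)
Conditions: iBu2AlH (1.1 equiv), CH2Cl2, −78 °C; aq. KNaC4H4O6
Reagents that add atoms: none
Why: Partial reduction of a δ-lactone to the lactol, the tetrahedral aluminium hemiacetal being stable at −78 °C so that over-reduction is avoided and the alkenes are untouched.

Step 8
Reactants: 14 (5S)-5-[(3E,7E)-4,8,12-trimethyltrideca-3,7,11-trien-1-yl]oxan-2-ol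
Product: 16 methyl 2-[(2R,5S)-5-[(3E,7E)-4,8,12-trimethyltrideca-3,7,11-trien-1-yl]oxan-2-yl]acetate, via hydroxy enoate 15 (not isolated)
Conditions: Ph3P=CHCO2Me, PhMe, 80 °C; then KOtBu (0.2 equiv), THF, 0 °C → rt
Reagents that add atoms: methyl (triphenylphosphoranylidene)acetate COC(=O)C=P(c1ccccc1)(c1ccccc1)c1ccccc1
Why: Wittig olefination of the ring-opened hydroxy aldehyde followed by reversible 6-exo-trig oxa-Michael addition, in which the alkoxide-catalysed equilibrium should favour the chair with the C2 and C5 substituents both equatorial, so the C2 configuration (R, 2,5-trans) is set by thermodynamic control from C5.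

Step 9
Reactants: 16 methyl 2-[(2R,5S)-5-[(3E,7E)-4,8,12-trimethyltrideca-3,7,11-trien-1-yl]oxan-2-yl]acetate
Product: 20 methyl 2-[(2R,5S)-5-[(3E,7E)-4,8,12-trimethyltrideca-3,7,11-trien-1-yl]oxan-2-yl]prop-2-enoate, via lithium enolate 17 (not isolated), via Mannich base 18 (not isolated), via ammonium iodide 19 (not isolated)
Conditions: LiN(iPr)2, THF, −78 °C; CH2=NMe2+ I− (Eschenmoser's salt), −78 → 0 °C; then MeI, MeOH, rt; then aq. NaHCO3, CH2Cl2, rt
Reagents that add atoms: Eschenmoser's salt C=[N+](C)C.[I-]
Why: α-Methylenation by Mannich aminomethylation of the ester enolate, exhaustive N-methylation and E1cB loss of trimethylamine; at −78 °C the enolate should be trapped faster than it expels the ring oxygen, C2 is not deprotonated and keeps its configuration, and the transient α-stereocentre disappears in the elimination.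

Step 10
Reactants: 20 methyl 2-[(2R,5S)-5-[(3E,7E)-4,8,12-trimethyltrideca-3,7,11-trien-1-yl]oxan-2-yl]prop-2-enoate
Product: 22 rhopaloic acid A, via lithium carboxylate 21 (not isolated)
Conditions: LiOH·H2O, THF/MeOH/H2O, rt; then 1 M HCl to pH 3, 0 °C
Reagents that add atoms: lithium hydroxide [Li+].[OH-]
Why: Saponification (acyl–oxygen cleavage) of the methyl ester, with hydroxide at room temperature and a brief cold acidification expected to leave the C2 centre, the exocyclic alkene and the acid-sensitive triene intact.

**Compound list**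

1 | geranyl bromide, (2E)-1-bromo-3,7-dimethylocta-2,6-diene | BrC/C=C(\C)CCC=C(C)C | starting material
2 | trimethyl(prop-1-yn-1-yl)silane | CC#C[Si](C)(C)C | starting material
3 | [3-(trimethylsilyl)prop-2-yn-1-yl]lithium | [Li]CC#C[Si](C)(C)C | intermediate
4 | [(5E)-6,10-dimethylundeca-5,9-dien-1-yn-1-yl]trimethylsilane | C[Si](C)(C)C#CCC/C=C(\C)CCC=C(C)C | intermediate
5 | (5E)-6,10-dimethylundeca-5,9-dien-1-yne | C#CCC/C=C(\C)CCC=C(C)C | intermediate
6 | dimethyl[(1E,5E)-2,6,10-trimethylundeca-1,5,9-trien-1-yl]alumane | C[Al](C)/C=C(\C)CC/C=C(\C)CCC=C(C)C | intermediate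
7 | (1E,5E)-1-iodo-2,6,10-trimethylundeca-1,5,9-triene | I/C=C(\C)CC/C=C(\C)CCC=C(C)C | intermediate
8 | 4-(hydroxymethyl)cyclohexan-1-one | O=C1CCC(CO)CC1 | starting material
9 | (5R)-5-(hydroxymethyl)oxepan-2-one | O=C1CC[C@@H](CO)CCO1 | intermediate
10 | (5R)-5-(2-hydroxyethyl)oxan-2-one | O=C1CC[C@H](CCO)CO1 | intermediate
11 | (5R)-5-(2-iodoethyl)oxan-2-one | O=C1CC[C@H](CCI)CO1 | intermediate
12 | iodo{2-[(3R)-6-oxooxan-3-yl]ethyl}zinc | O=C1CC[C@H](CC[Zn]I)CO1 | intermediate
13 | (5S)-5-[(3E,7E)-4,8,12-trimethyltrideca-3,7,11-trien-1-yl]oxan-2-one | O=C1CC[C@H](CC/C=C(\C)CC/C=C(\C)CCC=C(C)C)CO1 | intermediate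
14 | (5S)-5-[(3E,7E)-4,8,12-trimethyltrideca-3,7,11-trien-1-yl]oxan-2-ol (C2 epimers) | OC1CC[C@H](CC/C=C(\C)CC/C=C(\C)CCC=C(C)C)CO1 | intermediate
15 | methyl (2E,6R,9E,13E)-6-(hydroxymethyl)-10,14,18-trimethylnonadeca-2,9,13,17-tetraenoate | COC(=O)/C=C/CC[C@H](CC/C=C(\C)CC/C=C(\C)CCC=C(C)C)CO | intermediate
16 | methyl 2-[(2R,5S)-5-[(3E,7E)-4,8,12-trimethyltrideca-3,7,11-trien-1-yl]oxan-2-yl]acetate | COC(=O)C[C@H]1CC[C@H](CC/C=C(\C)CC/C=C(\C)CCC=C(C)C)CO1 | intermediate
17 | lithium enolate of 16 | COC(O[Li])=C[C@H]1CC[C@H](CC/C=C(\C)CC/C=C(\C)CCC=C(C)C)CO1 | intermediate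
18 | methyl 3-(dimethylamino)-2-[(2R,5S)-5-[(3E,7E)-4,8,12-trimethyltrideca-3,7,11-trien-1-yl]oxan-2-yl]propanoate (α-epimers) | COC(=O)C(CN(C)C)[C@H]1CC[C@H](CC/C=C(\C)CC/C=C(\C)CCC=C(C)C)CO1 | intermediate
19 | {3-methoxy-3-oxo-2-[(2R,5S)-5-[(3E,7E)-4,8,12-trimethyltrideca-3,7,11-trien-1-yl]oxan-2-yl]propyl}trimethylammonium iodide | COC(=O)C(C[N+](C)(C)C)[C@H]1CC[C@H](CC/C=C(\C)CC/C=C(\C)CCC=C(C)C)CO1.[I-] | intermediate
20 | methyl 2-[(2R,5S)-5-[(3E,7E)-4,8,12-trimethyltrideca-3,7,11-trien-1-yl]oxan-2-yl]prop-2-enoate | COC(=O)C(=C)[C@H]1CC[C@H](CC/C=C(\C)CC/C=C(\C)CCC=C(C)C)CO1 | intermediate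
21 | lithium 2-[(2R,5S)-5-[(3E,7E)-4,8,12-trimethyltrideca-3,7,11-trien-1-yl]oxan-2-yl]prop-2-enoate | [Li+].[O-]C(=O)C(=C)[C@H]1CC[C@H](CC/C=C(\C)CC/C=C(\C)CCC=C(C)C)CO1 | intermediate
22 | rhopaloic acid A, 2-[(2R,5S)-5-[(3E,7E)-4,8,12-trimethyltrideca-3,7,11-trien-1-yl]oxan-2-yl]prop-2-enoic acid | C=C(C(=O)O)[C@H]1CC[C@H](CC/C=C(\C)CC/C=C(\C)CCC=C(C)C)CO1 | target

**Count and risks**

Total step count: 10. Longest linear sequence: 8 steps (steps 1, 2, 3, 6, 7, 8, 9, 10, from geranyl bromide).

Step 4 is the most likely to fail. The catalyst may discriminate poorly between the two enantiotopic migrating CH2 groups, because the free hydroxyl can compete for the Lewis acid and the CH2OH group gives only a small steric bias, so the lactone could form with low enantiomeric purity. The fallback sets out from 8 and replaces oxygen insertion by enantioselective deprotonation and oxidative cleavage. Ketone 8 would be silylated (t-BuPh2SiCl, imidazole, DMF) to 4-{[tert-butyl(diphenyl)silyl]oxymethyl}cyclohexan-1-one F1. Deprotonation with lithium bis[(R)-1-phenylethyl]amide or its enantiomer (whichever gives the 1R enol ether), LiCl and Me3SiCl as internal quench in THF at −78 °C should give tert-butyl(diphenyl){[(1R)-4-(trimethylsilyloxy)cyclohex-3-en-1-yl]methoxy}silane F2. Ozonolysis in CH2Cl2/MeOH at −78 °C with NaBH4 work-up should give (4R)-4-{[tert-butyl(diphenyl)silyl]oxymethyl}-6-hydroxyhexanoic acid F3. Bu4NF in THF followed by catalytic CSA should remove the silyl group and close the six-membered lactone, returning to the route at 10.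

Step 9 is the second risk. The β-alkoxy ester enolate may expel the ring oxygen (E1cB ring opening) before it is trapped, which would cost material and scramble C2 on reclosure; aminomethylation may also run twice. The fallback sets out from 16 and avoids any strong base by moving to the aldehyde oxidation level. Reduction with iBu2AlH in CH2Cl2 at −78 °C should give 2-[(2R,5S)-5-[(3E,7E)-4,8,12-trimethyltrideca-3,7,11-trien-1-yl]oxan-2-yl]acetaldehyde F4. Enamine-catalysed α-methylenation (aqueous CH2O, pyrrolidine and propionic acid as catalysts, i-PrOH, 45 °C) should give 2-[(2R,5S)-5-[(3E,7E)-4,8,12-trimethyltrideca-3,7,11-trien-1-yl]oxan-2-yl]prop-2-enal F5. Pinnick oxidation (NaClO2, NaH2PO4, 2-methylbut-2-ene in excess, t-BuOH/H2O) would then return to the route at 22.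

Step 8 is the third risk. The energy gap between the 2,5-trans and 2,5-cis oxanes is modest, so equilibration may stop short or give an inseparable mixture at C2. The fallback sets out from 13 and sets C2 kinetically instead. Addition of the lithium enolate of methyl acetate (LiN(iPr)2, MeOAc, THF, −78 °C) should give methyl 2-[(5S)-2-hydroxy-5-[(3E,7E)-4,8,12-trimethyltrideca-3,7,11-trien-1-yl]oxan-2-yl]acetate F6. Reduction with Et3SiH and BF3·OEt2 in CH2Cl2/MeCN at −78 → −40 °C should deliver hydride axially to the oxocarbenium ion whose C5 substituent sits pseudo-equatorial, placing the C2 side chain equatorial and trans to C5, and returns to the route at 16.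

**Further compounds**

F1 | step 4 | 4-{[tert-butyl(diphenyl)silyl]oxymethyl}cyclohexan-1-one | O=C1CCC(CO[Si](c2ccccc2)(c2ccccc2)C(C)(C)C)CC1
F2 | step 4 | tert-butyl(diphenyl){[(1R)-4-(trimethylsilyloxy)cyclohex-3-en-1-yl]methoxy}silane | C[Si](C)(C)OC1=CC[C@H](CO[Si](c2ccccc2)(c2ccccc2)C(C)(C)C)CC1
F3 | step 4 | (4R)-4-{[tert-butyl(diphenyl)silyl]oxymethyl}-6-hydroxyhexanoic acid | OC(=O)CC[C@@H](CO[Si](c1ccccc1)(c1ccccc1)C(C)(C)C)CCO
F4 | step 9 | 2-[(2R,5S)-5-[(3E,7E)-4,8,12-trimethyltrideca-3,7,11-trien-1-yl]oxan-2-yl]acetaldehyde | O=CC[C@H]1CC[C@H](CC/C=C(\C)CC/C=C(\C)CCC=C(C)C)CO1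
F5 | step 9 | 2-[(2R,5S)-5-[(3E,7E)-4,8,12-trimethyltrideca-3,7,11-trien-1-yl]oxan-2-yl]prop-2-enal | C=C(C=O)[C@H]1CC[C@H](CC/C=C(\C)CC/C=C(\C)CCC=C(C)C)CO1
F6 | step 8 | methyl 2-[(5S)-2-hydroxy-5-[(3E,7E)-4,8,12-trimethyltrideca-3,7,11-trien-1-yl]oxan-2-yl]acetate | COC(=O)CC1(O)CC[C@H](CC/C=C(\C)CC/C=C(\C)CCC=C(C)C)CO1
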